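Early on, a kinetic resolution is a race between mirror images: the single-handed catalyst takes left-handed substrate, L, and leaves right-handed substrate, S, nearly untouched, as the S readings show.

all flasks: left-handed substrate 0.077 M; right-handed substrate 0.077 M; partner 0.154 M; protic impurity 0.0231 M

|  | precatalyst | remark | time |
|---|---|---|---|
| eta | 0.19 mM | run made earlier |  |
| epsilon | 0.76 mM | run made earlier |  |
| flask | 0.38 mM |  | 5.0 min |

| run | time / min | right-handed substrate / % | left-handed substrate / % | left-handed product / % |
|---|---|---|---|---|
| eta | 1.50 | 50 | 17 | 32 |
| eta | 3.00 | 50 | 2 | 48 |
| eta | 5.00 | 50 | 0 | 49 |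
| eta | 6.00 | 51 | 0 | 50 |
| epsilon | 0.833 | 50 | 7 | 42 |
| epsilon | 2.00 | 53 | 1 | 46 |
| epsilon | 4.00 | 45 | 0 | 49 |
| epsilon | 6.00 | 48 | 0 | 50 |

(readings scatter by 1.5 percentage points)

- free catalyst is single-handed; left-handed substrate and right-handed substrate are mirror images of each other, charged as a racemate, each of them at the stated concentration

1. whether the excess of right-handed substrate over left-handed substrate among what is left of the two reaches 99 % by 5.0 min (yes / no)
2. the highest excess of right-handed substrate over left-handed substrate among what is left of the two up to 5.0 min

Charged equal, S and L start with ln(S/L) at nil. An excess of 99 % means S/L = 199, so L must reach 0.251 % of the total. A reading scatters by 1.5 percentage points, so the tables cannot show that level directly, and we reckon it instead: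

N = ln(S/L) = 5.29

This is the clearing number, the e-foldings of L against S that the wanted excess takes.

In the opening stretch the eta run gains N at an average rate k, taken from its first reading:

k(eta) = 0.719 min⁻¹

and the epsilon run gives

k(epsilon) = 2.36 min⁻¹

In the middle of the eta run, N climbs at a read 1.43 min⁻¹, faster than in the opening stretch, so in the eta run something is still coming on after the start. That reading is rough, since it rests on an L of 2 %.

For the end we take the slow opening rate as the safe one. The flask holds twice the eta precatalyst and half the epsilon one, so it sits midway on a log scale:

k(flask) = 1.30 min⁻¹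

time needed = N/k(flask) = 4.06 min

Our answer for the flask is therefore yes, with 99.7 % at 5.0 min. The forecast also says yes, but gives 100 % where we give the figure above, and adds: “There is no clear sign of catalyst death”.

The flask gives yes and >99.9 %.

    partner + catalyst intermediate A → free catalyst + left-handed product (k = 82.0 L mol⁻¹ s⁻¹)
    partner + catalyst intermediate B → free catalyst + right-handed product (k = 1.20 L mol⁻¹ s⁻¹)
    free catalyst + right-handed substrate ⇌ catalyst intermediate B (K = 5.10 L mol⁻¹, k = 2100 L mol⁻¹ s⁻¹)
    partner + protic impurity → quenched reagent (k = 0.160 L mol⁻¹ s⁻¹)
    free catalyst + left-handed substrate ⇌ catalyst intermediate A (K = 96.0 L mol⁻¹, k = 780 L mol⁻¹ s⁻¹)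
    partner + precatalyst → free catalyst + spent reagent (k = 0.140 L mol⁻¹ s⁻¹)

The flask spends its N by 2.38 min, an average of 2.22 min⁻¹, with twice that time allowed. The largest single effect on the excess at 5.0 min is the back reaction of catalyst intermediate B to free catalyst and right-handed substrate. Take that return away from the same flask, and the part reacted at 5.0 min drops from 51.1 % to 11.4 %. The excess then stands at −8.17 %, a clearing number of −0.164 against the 5.29 wanted.

Readings and results come from a simulation on assumed constants, noise included.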